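The data are simulated with made-up constants; noise was put on by code.

The vessel is a closed, stirred flask held at one temperature under a fixed gas phase, and the oak run is this same flask followed for its first minutes.

| setting | oak | flask |
|---|---|---|
| substrate | 1.6 M | 1.6 M |
| gas phase | 200 mM (held) | 200 mM (held) |
| protic impurity | 0.80 M | 0.800 M |
| free catalyst | 3.2 mM | 3.2 mM |
| remark | the very flask that is asked about, followed so far |  |
| time |  | 20 min |

oak run (percent of the substrate charged)

| time / min | target / % | substrate / % |
|---|---|---|
| 0.417 | 1.5 | 98.4 |
| 1.33 | 6.4 | 92.1 |
| 2.50 | 9.5 | 87.4 |
| 4.00 | 11.3 | 84.0 |

(scatter of a reading: 0.3 percentage points)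

- at the start none of the gas is dissolved
- the numbers in the tables scatter by 0.3 percentage points (one standard deviation)
- candidate steps: free catalyst -> spent catalyst; target <-> isomer of the product; substrate + dissolved gas + free catalyst -> free catalyst + target; gas phase <-> dissolved gas; dissolved gas + protic impurity -> quenched reagent

1. the target standing at 20 min, as a percentage of the substrate charged
2. concentration of dissolved gas in solution at 5.0 min, in percent of saturation
3. the change that raises the amount of target at 20 min, in percent of the substrate charged most ("none" if none brings more than 2 percentage points) (epsilon / zeta / gamma / none)
4. amount of target at 20 min, in percent of the substrate charged, after gamma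

- epsilon: doubling the saturation concentration of gas phase, all else as stated
- zeta: doubling the amount of free catalyst, all else as stated
- gamma: doubling the transfer coefficient of the gas phase, all else as stated

The free catalyst is the smallest charge in this flask, so I write its balance: each free catalyst turns over substrate until it becomes spent catalyst, and the flask's yield follows from that lifetime output. By the last oak reading the flask has lost 16.0% of its substrate, and target makes up 70.6% of that loss. My floor is the target read at that moment, 11.3%.

For the ceiling I look at the last intervals, where the substrate falls by 4.7 percentage points and then 3.4 points. Per minute, I read a fade of that rate of 0.429 min⁻¹. Carried on at that fade, the rate leaves a tail of 3.83% of further loss. I take this tail as the high end of my bracket, an estimate and not a proven limit. At the oak run's share, my upper estimate for target is 14.0%.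

I can't narrow this by hand, so I take the middle of the tail. That gives the lifetime output, or turnover number, the substrate lost per catalyst charged: 89.6. My own figure for target is then 12.7%.

The forecast says 11.7%, inside my bracket and below my figure, holding that “the catalyst is dying”. It also gives 75% of saturation, epsilon as the best change, and 14.8% after gamma.

The flask gives 12.6%, with 73.6% of saturation, epsilon as the best change at 11 points, and 17.0% after gamma, so the forecast stands.

    free catalyst → spent catalyst (k = 0.0110 s⁻¹)
    target ⇌ isomer of the product (K = 0.430, k = 0.0220 s⁻¹)
    substrate + dissolved gas + free catalyst → free catalyst + target (k = 8.10 L² mol⁻² s⁻¹)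
    gas phase ⇌ dissolved gas, rate k4*(csat - [dissolved gas]) (kL = 0.0260 s⁻¹)
    dissolved gas + protic impurity → quenched reagent (k = 0.0140 L mol⁻¹ s⁻¹)

For its target figure to go wrong the charge would have to move: with free catalyst at 5.33 mM the answer has moved by 5 points. The substrate left in this flask at 20.0 min gives an output of 90.2. Carried to the neighbour with 0.0019 M of free catalyst, my output of 89.6 leaves 89.4% of the substrate, and that neighbour holds 88%.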